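**Retrosynthetic overview**
1. Target 11 ⇒ salicylaldehyde ether 8. In the last flask the pyranone ring is closed with Ph3P=C=C=O (phenol acylation, intramolecular Wittig) and the oxolane ring by acid (epoxide hydrolysis, then allyl-cation etherification).
2. 8 ⇒ Mitsunobu union (ArO–CH2 bond) of 2,4-dihydroxy-3,5-dimethoxybenzaldehyde 3 with epoxy diol 7.
3. 7 ⇒ Sharpless epoxidation of diene diol 6 ⇐ Schenck ene reaction of geraniol 4. C2 is set here, C3 by inversion in the last step, C5 in the ring closure.
4. 3 ⇐ syringaldehyde 1 by bromination and copper-mediated hydroxylation.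
5. Ring order: benzene ring bought with 1; temporary oxirane in step 4; pyranone, then oxolane, both in step 6.

Assumption: the target is the (2S,3R,5R)-oxolane that the SMILES defines, and Ph3P=C=C=O, (2R,3R)-(+)-diethyl tartrate, DIAD and PPh3 are bought.

**Step 1**
Reactants: 1 syringaldehyde (4-hydroxy-3,5-dimethoxybenzaldehyde)
Product: 2 2-bromo-4-hydroxy-3,5-dimethoxybenzaldehyde
Conditions: Br2 (1.05 equiv), AcOH, rt
Reagents that add atoms: bromine, BrBr
Why: Electrophilic aromatic bromination, in which the only free positions (C2 and C6, equivalent) are ortho and para to the two methoxy groups, so one monobromide forms.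

**Step 2**
Reactants: 2 2-bromo-4-hydroxy-3,5-dimethoxybenzaldehyde
Product: 3 2,4-dihydroxy-3,5-dimethoxybenzaldehyde
Conditions: NaOH (aq), Cu powder (cat.), reflux; then HCl (aq)
Reagents that add atoms: sodium hydroxide, [Na+].[OH-]
Why: Ullmann-type copper-mediated hydroxylation of an aryl bromide activated by the ortho formyl group, as in the classical 5-bromovanillin to 5-hydroxyvanillin conversion, with the phenoxide form shielding the aldehyde from Cannizzaro reaction.

**Step 3**
Reactants: 4 geraniol ((2E)-3,7-dimethylocta-2,6-dien-1-ol)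
Product: 6 (2E,5E)-3,7-dimethylocta-2,5-diene-1,7-diol, via allylic hydroperoxide 5 (not isolated)
Conditions: O2, tetraphenylporphyrin (cat.), hν (visible), CH2Cl2, 0 °C; then PPh3, 0 °C → rt
Reagents that add atoms: dioxygen, O=O
Why: Schenck ene reaction of singlet oxygen at the electron-rich 6,7-alkene (the 2,3-alkene is deactivated by the allylic hydroxyl) gives the tertiary hydroperoxide with a new E-alkene, PPh3 reduces the O–O bond, and the roughly equal amount of the 2,7-diene-1,6-diol regioisomer is removed by chromatography.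

**Step 4**
Reactants: 6 (2E,5E)-3,7-dimethylocta-2,5-diene-1,7-diol
Product: 7 [(2S,3S)-3-[(2E)-4-hydroxy-4-methylpent-2-en-1-yl]-3-methyloxiran-2-yl]methanol
Conditions: Ti(OiPr)4 (0.2 equiv), (2R,3R)-(+)-diethyl tartrate (0.25 equiv), t-BuOOH, 4 Å molecular sieves, CH2Cl2, −20 °C
Reagents that add atoms: tert-butyl hydroperoxide, CC(C)(C)OO
Why: Sharpless asymmetric epoxidation, in which only the primary allylic alcohol is a competent substrate (tertiary allylic alcohols react very slowly) and the (+)-tartrate delivers oxygen to the face that gives the (2S,3S)-epoxide, as for geraniol.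

**Step 5**
Reactants: 3 2,4-dihydroxy-3,5-dimethoxybenzaldehyde; 7 [(2S,3S)-3-[(2E)-4-hydroxy-4-methylpent-2-en-1-yl]-3-methyloxiran-2-yl]methanol
Product: 8 2-hydroxy-4-{[(2S,3S)-3-[(2E)-4-hydroxy-4-methylpent-2-en-1-yl]-3-methyloxiran-2-yl]methoxy}-3,5-dimethoxybenzaldehyde
Conditions: PPh3, DIAD, THF, 0 °C → rt
Reagents that add atoms: none
Why: Mitsunobu etherification, in which the 4-OH (para to the formyl group and not hydrogen-bonded) is the more acidic phenol and attacks the primary alkoxyphosphonium ion, while the chelated 2-OH, the tertiary alcohol and both oxirane stereocentres are untouched.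

**Step 6**
Reactants: 8 2-hydroxy-4-{[(2S,3S)-3-[(2E)-4-hydroxy-4-methylpent-2-en-1-yl]-3-methyloxiran-2-yl]methoxy}-3,5-dimethoxybenzaldehyde
Product: 11 7-{[(2S,3R,5R)-3-hydroxy-3-methyl-5-(2-methylprop-1-en-1-yl)oxolan-2-yl]methoxy}-6,8-dimethoxy-2H-chromen-2-one, via coumarin epoxy alcohol 9 (not isolated), via coumarin triol 10 (not isolated)
Conditions: Ph3P=C=C=O (1.1 equiv), toluene, 80 °C; then aq. HClO4 (0.2 equiv), THF/H2O (9:1), 0 °C → rt
Reagents that add atoms: (triphenylphosphoranylidene)ketene, O=C=C=P(c1ccccc1)(c1ccccc1)c1ccccc1; water, O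
Why: Proposed new method: Ph3P=C=C=O acylates the chelated phenol and the ester ylide closes the pyranone by intramolecular Wittig reaction (the known Bestmann coumarin annulation), after which the acid opens the trisubstituted oxirane with water at the tertiary carbon with inversion (C3 becomes R, the C2 oxygen is kept, and this regioselectivity preserves the enantiopurity), ionises the tertiary allylic alcohol to a dimethylallyl cation and lets the freed C2 hydroxyl close the oxolane 5-exo at the secondary terminus, the alkenyl group expected to end trans to the CH2OAr and CH3 groups (5R) because the cation is approached on the less hindered face and the allylic ether can re-ionise and equilibrate; the closest known reactions are the acid hydrolysis of trisubstituted epoxides with inversion and the acid cyclisation of tertiary allylic diols to rose oxide.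

**Compound list**
1 | syringaldehyde (4-hydroxy-3,5-dimethoxybenzaldehyde) | COc1cc(C=O)cc(OC)c1O | starting material
2 | 2-bromo-4-hydroxy-3,5-dimethoxybenzaldehyde | COc1cc(C=O)c(Br)c(OC)c1O | intermediate
3 | 2,4-dihydroxy-3,5-dimethoxybenzaldehyde | COc1cc(C=O)c(O)c(OC)c1O | intermediate
4 | geraniol ((2E)-3,7-dimethylocta-2,6-dien-1-ol) | CC(C)=CCC/C(C)=C/CO | starting material
5 | (2E,5E)-7-hydroperoxy-3,7-dimethylocta-2,5-dien-1-ol | OC/C=C(C)/C/C=C/C(C)(C)OO | intermediate
6 | (2E,5E)-3,7-dimethylocta-2,5-diene-1,7-diol | OC/C=C(C)/C/C=C/C(C)(C)O | intermediate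
7 | [(2S,3S)-3-[(2E)-4-hydroxy-4-methylpent-2-en-1-yl]-3-methyloxiran-2-yl]methanol | OC[C@@H]1O[C@@]1(C)C/C=C/C(C)(C)O | intermediate
8 | 2-hydroxy-4-{[(2S,3S)-3-[(2E)-4-hydroxy-4-methylpent-2-en-1-yl]-3-methyloxiran-2-yl]methoxy}-3,5-dimethoxybenzaldehyde | COc1cc(C=O)c(O)c(OC)c1OC[C@@H]1O[C@@]1(C)C/C=C/C(C)(C)O | intermediate
9 | 7-{[(2S,3S)-3-[(2E)-4-hydroxy-4-methylpent-2-en-1-yl]-3-methyloxiran-2-yl]methoxy}-6,8-dimethoxy-2H-chromen-2-one | COc1cc2ccc(=O)oc2c(OC)c1OC[C@@H]1O[C@@]1(C)C/C=C/C(C)(C)O | intermediate
10 | 7-{[(2S,3R,5E)-2,3,7-trihydroxy-3,7-dimethyloct-5-en-1-yl]oxy}-6,8-dimethoxy-2H-chromen-2-one | COc1cc2ccc(=O)oc2c(OC)c1OC[C@H](O)[C@](C)(O)C/C=C/C(C)(C)O | intermediate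
11 | 7-{[(2S,3R,5R)-3-hydroxy-3-methyl-5-(2-methylprop-1-en-1-yl)oxolan-2-yl]methoxy}-6,8-dimethoxy-2H-chromen-2-one | COc1cc2ccc(=O)oc2c(OC)c1OC[C@@H]1O[C@@H](C=C(C)C)C[C@@]1(C)O | target

**Totals**
Total steps: 6. Longest linear sequence: 4 (steps 3, 4, 5, 6; the arene branch, steps 1, 2, 5, 6, is equally long).

**Three steps most likely to fail**

Step 6. The C5 centre is set by substrate control only, so the C5 epimer may form in a substantial amount. The tertiary C3 hydroxyl could also capture the cation at its tertiary end to give a dihydropyran. The fallback sets out from 8 and comes back at 11. The annulation with Ph3P=C=C=O is run alone and 9 is isolated. Heating 9 in water/1,4-dioxane at pH 7 and 80 °C opens the oxirane at the tertiary carbon without ionising the allylic alcohol, and 10 is isolated. 10 is then cyclised with the zerovalent palladium source Pd2(dba)3·CHCl3, a DACH-phenyl Trost ligand and Et3B in THF. Et3B activates the tertiary allylic hydroxyl for ionisation, and the two faces of the dimethylallyl palladium complex interconvert through the gem-dimethyl terminus. The ligand enantiomer (both are run, the one giving the 2,5-trans oxolane is kept) therefore decides the configuration at C5 when the C2 oxygen closes the ring. This detour makes no compound outside the list (F0).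

Step 2. The electron-rich phenoxide may react sluggishly in the Ullmann hydroxylation, or the aldehyde may degrade in hot alkali. The fallback sets out from 2 and comes back at 3. Miyaura borylation (B2pin2, Pd(OAc)2, SPhos, KOAc, 1,4-dioxane, 90 °C) gives 4-hydroxy-3,5-dimethoxy-2-(4,4,5,5-tetramethyl-1,3,2-dioxaborolan-2-yl)benzaldehyde F1. N-methylmorpholine N-oxide in CH2Cl2 at rt then oxidises the C–B bond to the phenol 3. An N-oxide is used in place of peroxide so that the hydroxybenzaldehyde does not undergo Dakin cleavage.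

Step 5. The hindered 4-OH, flanked by two methoxy groups, may couple slowly, and some 2-O-alkylation may occur. The fallback sets out from 7 and comes back at 8. Selective sulfonylation of the primary hydroxyl (TsCl, Et3N, DMAP cat., CH2Cl2, 0 °C) gives [(2S,3S)-3-[(2E)-4-hydroxy-4-methylpent-2-en-1-yl]-3-methyloxiran-2-yl]methyl 4-methylbenzenesulfonate F2. Williamson alkylation of 3 with F2 under weak base (CsHCO3, MeCN, 60 °C) deprotonates only the more acidic 4-OH and gives 8 with the oxirane intact.

**Further compounds**
F1 | step 2 | 4-hydroxy-3,5-dimethoxy-2-(4,4,5,5-tetramethyl-1,3,2-dioxaborolan-2-yl)benzaldehyde | COc1cc(C=O)c(B2OC(C)(C)C(C)(C)O2)c(OC)c1O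
F2 | step 5 | [(2S,3S)-3-[(2E)-4-hydroxy-4-methylpent-2-en-1-yl]-3-methyloxiran-2-yl]methyl 4-methylbenzenesulfonate | Cc1ccc(cc1)S(=O)(=O)OC[C@@H]1O[C@@]1(C)C/C=C/C(C)(C)O
F0 | step 6 | none | none
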